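**Plan**

- Enabling feature: ring B carries its two oxygens para to each other at C2' and C5', with C3' and C4' unsubstituted. This C2'–C3'–C4'–C5' unit with oxygen at both ends is the carbon skeleton of a 2-alkoxyfuran, and C1' and C6' are the two carbons of an alkyne attached to C2 of the chromone.
- Cuts, in retrosynthetic order: the 5-O–H back to 5-O–CH3 and the 5'-O–CH3 back to 5'-OH; then C1'–C2' and C6'–C5' of ring B (Diels–Alder addition and bridge opening); then the C≡C bond (aldehyde homologation); then O1–C2 and C2–C3 of ring C (Claisen condensation and cyclodehydration); last the aryl–acetyl bond.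
- Forward order: ring A is bought as 3,4,5-trimethoxyphenol (1). Ring C is closed in step 3 (compound 6) and its 2-methyl group is taken to the ethynyl group (8). Ring B is built last from 2-methoxyfuran (9), followed by two O-methyl adjustments.
- Stereochemistry: the target has no stereocentre and no stereogenic double bond; the two bridgehead centres of the transient cycloadduct are erased on aromatisation.

Key step: step 6

Remark: the cycloaddition in step 6 is written with the orientation expected from the polarisation of both partners (furan C5 to the alkyne terminus). The opposite orientation would give the isomeric 2'-hydroxy-5'-methoxy phenol, which step 7 would convert into the same compound 12.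

**Route**

Step 1
Reactants: 1 3,4,5-trimethoxyphenol
Product: 2 1,2,3,5-tetramethoxybenzene
Conditions: MeI, K2CO3, DMF, rt
Reagents that add atoms: iodomethane, CI
Why: Williamson O-methylation of the phenoxide by SN2 attack on iodomethane, giving the symmetrical tetramethyl ether.

Step 2
Reactants: 2 1,2,3,5-tetramethoxybenzene
Product: 4 1-(2-hydroxy-3,4,6-trimethoxyphenyl)ethanone, via 1-(2,3,4,6-tetramethoxyphenyl)ethanone 3 (not isolated)
Conditions: AcCl, AlCl3 (2.5 equiv), Et2O, 0 °C to reflux; aq. HCl work-up
Reagents that add atoms: acetyl chloride, CC(Cl)=O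
Why: Friedel–Crafts acylation at one of the two equivalent free positions of 2 gives 3, and AlCl3 chelated to the new ketone then cleaves the ortho methoxy group that is flanked by a second methoxy group, the usual site selectivity for 2,3-dimethoxyaryl ketones, which fixes the later 5,7,8-oxygenation pattern.

Step 3
Reactants: 4 1-(2-hydroxy-3,4,6-trimethoxyphenyl)ethanone
Product: 6 5,7,8-trimethoxy-2-methyl-4H-chromen-4-one, via 1-(2-hydroxy-3,4,6-trimethoxyphenyl)butane-1,3-dione 5 (not isolated)
Conditions: NaH, EtOAc, THF, reflux; then conc. HCl, MeOH, 50 °C (same pot)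
Reagents that add atoms: ethyl acetate, CCOC(C)=O
Why: crossed Claisen condensation of the sodium enolate of 4 with ethyl acetate gives β-diketone 5, which on acidification undergoes cyclodehydration (phenol oxygen onto the distal carbonyl, then loss of water) to the 2-methylchromone, the standard entry to this ring system.

Step 4
Reactants: 6 5,7,8-trimethoxy-2-methyl-4H-chromen-4-one
Product: 7 5,7,8-trimethoxy-4-oxo-4H-chromene-2-carbaldehyde
Conditions: SeO2, 1,4-dioxane, reflux
Reagents that add atoms: selenium dioxide, O=[Se]=O
Why: Riley oxidation, in which the 2-methyl group, vinylogously activated by the C4 carbonyl, reacts with SeO2 by an ene reaction and [2,3]-sigmatropic shift to the aldehyde, as established for 2-methylchromones and 2-methylquinolines.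

Step 5
Reactants: 7 5,7,8-trimethoxy-4-oxo-4H-chromene-2-carbaldehyde
Product: 8 2-ethynyl-5,7,8-trimethoxy-4H-chromen-4-one
Conditions: dimethyl (1-diazo-2-oxopropyl)phosphonate, K2CO3, MeOH/THF, 0 °C to rt
Reagents that add atoms: dimethyl (1-diazo-2-oxopropyl)phosphonate, COP(=O)(OC)C(=[N+]=[N-])C(C)=O
Why: Ohira–Bestmann variant of the Seyferth–Gilbert homologation, in which methanolysis of the reagent releases the dimethyl diazomethylphosphonate anion that olefinates the aldehyde, and loss of N2 with a 1,2-hydrogen shift gives the terminal alkyne under carbonate conditions that the pyranone should tolerate at 0 °C.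

Step 6
Reactants: 8 2-ethynyl-5,7,8-trimethoxy-4H-chromen-4-one; 9 2-methoxyfuran
Product: 11 2-(5-hydroxy-2-methoxyphenyl)-5,7,8-trimethoxy-4H-chromen-4-one, via 1-methoxy-7-oxanorbornadiene cycloadduct 10 (not isolated)
Conditions: 9 (4 equiv), ZnCl2 (1.0 M in Et2O, 1 equiv), CH2Cl2, 0 °C to rt; then 1 M HCl wash
Reagents that add atoms: none
Why: Proposed new method: ZnCl2 held between the C4 carbonyl and the 5-methoxy oxygen gives the pyranone pyrylium character, so the ethynyl group behaves as a vinylogous ynone whose terminal carbon is attacked by the nucleophilic C5 of furan 9, and bonding of the furan C2 to the inner alkyne carbon completes an asynchronous [4+2] cycloaddition to the 1-methoxy-7-oxanorbornadiene 10. The bridge C–O bond at the methoxy-bearing bridgehead then ionises to an oxocarbenium ion, and loss of the proton at the other bridgehead carbon aromatises the ring to the para-methoxyphenol 11. The closest known reaction type is the cycloaddition and bridge opening of 2-methoxyfuran with acetylenic esters and ketones to 4-methoxyphenols, the acceptor here lying one vinylogous position further from the carbonyl. Ring B is closed as a six-membered carbocycle by intermolecular [4+2] cycloaddition, both new bonds (C1'–C2' and C6'–C5') arising in the same operation. No stereocentre is set, since the two bridgehead centres of 10 vanish on aromatisation. The step needs chemoselectivity for the alkyne over the C2=C3 bond and over conjugate attack at C2, which the unhindered terminal alkyne should secure against the trisubstituted pyranone double bond, while the orientation (methoxy next to C1') follows from the polarisation and is not critical because step 7 methylates the phenol.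

Step 7
Reactants: 11 2-(5-hydroxy-2-methoxyphenyl)-5,7,8-trimethoxy-4H-chromen-4-one
Product: 12 2-(2,5-dimethoxyphenyl)-5,7,8-trimethoxy-4H-chromen-4-one
Conditions: MeI, K2CO3, acetone, reflux
Reagents that add atoms: iodomethane, CI
Why: Williamson O-methylation of the only free phenol, which gives the same 2',5'-dimethoxy ring B whichever way round the furan added in step 6.

Step 8
Reactants: 12 2-(2,5-dimethoxyphenyl)-5,7,8-trimethoxy-4H-chromen-4-one
Product: 13 2-(2,5-dimethoxyphenyl)-5-hydroxy-7,8-dimethoxy-4H-chromen-4-one (5-hydroxy-7,8,2',5'-tetramethoxyflavone)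
Conditions: BCl3 (1 M in CH2Cl2), CH2Cl2, −20 to 0 °C; then H2O
Reagents that add atoms: none
Why: chelation-controlled Lewis acid demethylation, in which BCl3 bridges the C4 carbonyl and the peri 5-methoxy oxygen and chloride cleaves only that O–CH3 bond, the standard way to free the 5-hydroxyl of polymethoxyflavones while the four non-chelated methoxy groups remain.

**Compound list**

1 | 3,4,5-trimethoxyphenol | COc1cc(O)cc(OC)c1OC | starting material
2 | 1,2,3,5-tetramethoxybenzene | COc1cc(OC)c(OC)c(OC)c1 | intermediate
3 | 1-(2,3,4,6-tetramethoxyphenyl)ethanone | CC(=O)c1c(OC)cc(OC)c(OC)c1OC | intermediate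
4 | 1-(2-hydroxy-3,4,6-trimethoxyphenyl)ethanone | CC(=O)c1c(OC)cc(OC)c(OC)c1O | intermediate
5 | 1-(2-hydroxy-3,4,6-trimethoxyphenyl)butane-1,3-dione | CC(=O)CC(=O)c1c(OC)cc(OC)c(OC)c1O | intermediate
6 | 5,7,8-trimethoxy-2-methyl-4H-chromen-4-one | Cc1cc(=O)c2c(OC)cc(OC)c(OC)c2o1 | intermediate
7 | 5,7,8-trimethoxy-4-oxo-4H-chromene-2-carbaldehyde | O=Cc1cc(=O)c2c(OC)cc(OC)c(OC)c2o1 | intermediate
8 | 2-ethynyl-5,7,8-trimethoxy-4H-chromen-4-one | C#Cc1cc(=O)c2c(OC)cc(OC)c(OC)c2o1 | intermediate
9 | 2-methoxyfuran | COc1ccco1 | starting material
10 | 2-(1-methoxy-7-oxabicyclo[2.2.1]hepta-2,5-dien-2-yl)-5,7,8-trimethoxy-4H-chromen-4-one (racemic, one enantiomer drawn; the oxygen bridge fixes the relative configuration of the two bridgeheads) | CO[C@]12C=C[C@H](O1)C=C2c3cc(=O)c4c(OC)cc(OC)c(OC)c4o3 | intermediate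
11 | 2-(5-hydroxy-2-methoxyphenyl)-5,7,8-trimethoxy-4H-chromen-4-one | COc1ccc(O)cc1-c1cc(=O)c2c(OC)cc(OC)c(OC)c2o1 | intermediate
12 | 2-(2,5-dimethoxyphenyl)-5,7,8-trimethoxy-4H-chromen-4-one | COc1ccc(OC)c(-c2cc(=O)c3c(OC)cc(OC)c(OC)c3o2)c1 | intermediate
13 | 2-(2,5-dimethoxyphenyl)-5-hydroxy-7,8-dimethoxy-4H-chromen-4-one (5-hydroxy-7,8,2',5'-tetramethoxyflavone) | COc1ccc(OC)c(-c2cc(=O)c3c(O)cc(OC)c(OC)c3o2)c1 | target

**Step count**

Total: 8 steps. Longest linear sequence: 8 steps (1 to 13); 2-methoxyfuran 9 enters at step 6.

**Steps most likely to fail**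

1. Step 6. The alkyne is activated only through the C2=C3 bond, so cycloaddition may be slower than ZnCl2-induced decomposition or oligomerisation of the furan. The furan may also add in Michael fashion through its C5 to the alkyne terminus without closing the second bond. The fallback uses known chemistry and gives up the furan route to ring B. It sets out from acetophenone 4, which is acylated with 2,5-dimethoxybenzoyl chloride in pyridine to 2-acetyl-3,5,6-trimethoxyphenyl 2,5-dimethoxybenzoate F1. Baker–Venkataraman rearrangement (KOH, pyridine, 50 °C) should then give 1-(2,5-dimethoxyphenyl)-3-(2-hydroxy-3,4,6-trimethoxyphenyl)propane-1,3-dione F2. Cyclodehydration with catalytic H2SO4 in AcOH should close ring C and return to the route at compound 12, before step 8.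

2. Step 5. Methoxide may add to C2 of the pyranone or in 1,6-fashion to the newly formed ethynyl group, or open the pyranone ring, before the homologation is complete. The fallback avoids alkoxide in a protic medium and sets out from aldehyde 7. Wittig bromomethylenation with Ph3P=CHBr (from (bromomethyl)triphenylphosphonium bromide and KOt-Bu, THF, −78 °C) should give mainly 2-[(Z)-2-bromoethenyl]-5,7,8-trimethoxy-4H-chromen-4-one F3. Its vinylic hydrogen lies anti to bromine, so dehydrobromination with Bu4NF in DMF should deliver the alkyne and return to the route at compound 8.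

3. Step 4. The oxidation may run on to the carboxylic acid, or stall with selenium-containing by-products that are hard to remove from the polar aldehyde. The fallback sets out from 2-methylchromone 6. Condensation of the vinylogously acidic methyl group with N,N-dimethylformamide dimethyl acetal (DMF, 120 °C) should give 2-[(E)-2-(dimethylamino)ethenyl]-5,7,8-trimethoxy-4H-chromen-4-one F4. Oxidative cleavage of this enamine with NaIO4 in THF/H2O at rt should return to the route at aldehyde 7.

**Further compounds**

F1 | step 6 | 2-acetyl-3,5,6-trimethoxyphenyl 2,5-dimethoxybenzoate | COc1ccc(OC)c(C(=O)Oc2c(OC)c(OC)cc(OC)c2C(C)=O)c1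
F2 | step 6 | 1-(2,5-dimethoxyphenyl)-3-(2-hydroxy-3,4,6-trimethoxyphenyl)propane-1,3-dione | COc1ccc(OC)c(C(=O)CC(=O)c2c(OC)cc(OC)c(OC)c2O)c1
F3 | step 5 | 2-[(Z)-2-bromoethenyl]-5,7,8-trimethoxy-4H-chromen-4-one | Br/C=C\c1cc(=O)c2c(OC)cc(OC)c(OC)c2o1
F4 | step 4 | 2-[(E)-2-(dimethylamino)ethenyl]-5,7,8-trimethoxy-4H-chromen-4-one | CN(C)/C=C/c1cc(=O)c2c(OC)cc(OC)c(OC)c2o1
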